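Begin by asking what one number carries the earlier runs over to the new flasks.

| flask | Z | Q | remark | time |
|---|---|---|---|---|
| noon | 0.32 mM | 1.1 equiv (in portions, 4) | run made earlier; portions every 1.0 min |  |
| summer | 1.1 mM | 1.1 equiv (in portions, 4) | run made earlier; portions every 1.0 min |  |
| autumn | 3.4 mM | 1.1 equiv (in portions, 4) | run made earlier; portions every 1.0 min |  |
| amber | 1.0 mM | 1.10 equiv (in portions, 4) | the portions of Q follow each other after 1.0 min, the first at the start | 4.0 min |
| green | 3.0 mM | 1.10 equiv (in portions, 4) | the portions of Q follow each other after 1.0 min, the first at the start | 4.0 min |
| red | 2.0 mM | 1.10 equiv (in portions, 4) | the portions of Q follow each other after 1.0 min, the first at the start | 4.0 min |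
| blue | 0.25 mM | 1.10 equiv (in portions, 4) | the portions of Q follow each other after 1.0 min, the first at the start | 4.0 min |
| teal | 0.50 mM | 1.10 equiv (in portions, 4) | the portions of Q follow each other after 1.0 min, the first at the start | 4.0 min |
| ochre | 4.0 mM | 1.10 equiv (in portions, 4) | the portions of Q follow each other after 1.0 min, the first at the start | 4.0 min |

- noon (time / min: X / %): 0.833: 0; 1.50: 1; 2.50: 6; 3.00: 7; 4.00: 11
- summer (time / min: X / %): 0.333: 0; 0.667: 2; 1.00: 3; 2.00: 11; 4.00: 21
- autumn (time / min: X / %): 0.833: 5; 1.50: 11; 2.50: 22; 3.00: 26; 4.00: 32

(standard deviation of a reading: 1.5 percentage points)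

* the flasks put in order of amount of X, in percent of the Z charged, best first, at 4.0 min (amber / green / red / blue / teal / ochre)
* the amount of X, in percent of the Z charged of the flask you put first, at 4.0 min
* the amount of X, in percent of the Z charged of the flask you put last, at 4.0 min



What differs between the new flasks? The starting concentration of Z, written c. The dosing and the time are held.

What do the earlier runs show at 4.0 min? X is 11% at 0.32 mM, 21% at 1.1 mM and 32% at 3.4 mM.

What do you carry from them? A slope. Taking ln of the yield against ln c from noon to summer gives 0.524. Call it n, the dilution exponent: the power by which the yield at the asked time follows c between two neighbouring runs, an apparent order of the yield in c. From summer to autumn the slope reckoned in this way is 0.373, which is smaller than n.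

And the ranking? Both slopes are above zero, so I rank by c, with ochre first and blue last.

Why not reckon each end flask from nothing? Blue lies close to noon, at a ratio of 0.781 in c. So I treat noon's reading as the large thing and compute a correction factor, 0.879. That gives blue 9.67%. The same step from autumn with the upper slope gives ochre 34.0%.

Where is this weak? Each reading carries 1.5 percentage points, so n is itself a reading, and the noon reading is the smallest of the three.

The forecast gives ochre > green > red > amber > teal > blue, with top 34% and low 9%. My top matches it, but my low stands above it. Its ground: “The order follows concentration”.

The flasks give ochre > green > red > amber > teal > blue, with top 35.8% and low 9.28%, so the forecast is right within its tolerance.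

    Z + Q ⇌ G (K = 2630 M⁻¹, k = 8.16 M⁻¹ s⁻¹)
    G ⇌ X (K = 1.00, k = 0.0185 s⁻¹)

The same correction goes to a neighbour flask, like blue but with 0.10 mM of Z, which lies further from noon. There n gives 5.98%, and the flask gives 4.28%. That gap of 1.7 points compares with 0.39 points on blue. Taking Z from blue's charge down to 0.100 mM moves X by 5 points. Between this neighbour and blue the exponent is 0.845, steeper than n.

(The data stem from a simulated flask on assumed constants, noise included.)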